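(All runs are simulated with made-up constants, noise included.)

The summer flask cannot convert more than 75.0% of its two substrates, because each substrate molecule takes one partner and the 0.30 M of partner falls short of the 0.400 M of substrate charged. The dawn flask, the one asked about, has the same partner over 0.200 M of substrate and starts with an excess of 0.100 M.

| setting | dawn | summer | flask |
|---|---|---|---|
| left-handed substrate | 0.10 M | 0.20 M | 0.10 M |
| right-handed substrate | 0.10 M | 0.20 M | 0.10 M |
| partner | 0.30 M | 0.30 M | 0.300 M |
| catalyst | 0.50 mM | 0.50 mM | 0.50 mM |
| remark | the very flask that is asked about, followed so far | run made earlier |  |
| time |  |  | 40 min |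

- dawn (time / min: left-handed product / %, right-handed product / %): 1.00: 42, 4; 2.00: 40, 15; 3.00: 41, 20; 6.00: 41, 29; 12.0: 38, 39
- summer (time / min: left-handed product / %, right-handed product / %): 3.00: 37, 10; 6.00: 39, 23; 10.0: 35, 29; 12.0: 32, 29; 15.0: 32, 33

(scatter of a reading: 2 percentage points)

- catalyst is single-handed; left-handed substrate and right-handed substrate are mirror images of each other, charged as a racemate, each of them at the stated concentration
- steps thought possible: partner + catalyst + left-handed substrate -> catalyst + left-handed product; partner + catalyst + right-handed substrate -> catalyst + right-handed product; left-handed product <-> right-handed product; partner -> decomposition product; partner -> decomposed reagent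
- an excess is the difference of the two amounts in percent of their sum
- an excess is below zero if the other one leads

- excess of left-handed product over right-handed product in the product at 50 s
- excess of left-handed product over right-handed product in the product at 40 min
- part of the left-handed substrate and right-handed substrate charged together that has reacted at 40 min

The left-handed substrate is taken as cleared by 3.00 min, so what is unreacted from then on is right-handed substrate. At a given c(partner) its decay is pseudo-first-order, and replacing c(partner) by its mean over an interval gives a clearing constant, the first-order rate of right-handed substrate loss per molar of partner. In the dawn flask the unreacted part falls from 39.0% to 23.0% by 12.0 min, while c(partner), counted from conversion with no decomposition, falls from 0.178 M to 0.146 M. The reading is 0.362 M⁻¹ min⁻¹.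

The summer flask crawls because its c(partner), counted the same way, is down to 0.0400 M at 15.0 min, which puts the right-handed substrate's half-life at 47.9 min, against 13.1 min in the dawn flask at 12.0 min.

Carried to 40 min in the dawn flask, still with no decomposition counted, so with partner ending at the excess plus the remaining substrate, the mean c(partner) comes to 0.130 M. That leaves 6.18% unreacted, a conversion of 93.8%. The exact second-order integral leaves 6.45%, so the mean costs 0.27 percentage points.

The forecast gave 71%, 0% and 83%, this last below the reckoning here, on the ground “So partner also decomposes, about 0.05/min, and this limits conversion.”

The flask gives 75.0%, −2.05% and 91.8%.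

    partner + catalyst + left-handed substrate → catalyst + left-handed product (k = 14600 M⁻² min⁻¹)
    partner + catalyst + right-handed substrate → catalyst + right-handed product (k = 760 M⁻² min⁻¹)
    left-handed product ⇌ right-handed product (k = 0.0872 min⁻¹)
    partner → decomposition product (k = 2.39 × 10⁻⁴ min⁻¹)
    partner → decomposed reagent (k = 0.00792 min⁻¹)

At 40.0 min the flask holds 0.0776 M of partner, and 0.362 M⁻¹ min⁻¹ on that gives the right-handed substrate a half-life of 24.7 min, beside 23 min for the step itself. At 0.354 min partner's half-life is 19 min by the right-handed step, shorter than its 88 min by conversion into decomposed reagent, and at 40.0 min decomposed reagent stands at 0.0376 M. In the neighbour with 0.12 M of partner, 0.362 M⁻¹ min⁻¹ on the mean of c(partner) from 0.0200 M to 0.00161 M gives 42.8% of right-handed substrate, and at 40.0 min that flask holds 41.5%.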